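Slowness is what this flask has to offer: in this kinetic resolution, the excess asked for needs the right-handed substrate to linger while the left-handed substrate leaves.

| flask | left-handed substrate | right-handed substrate | partner | protic impurity | remark | time |
|---|---|---|---|---|---|---|
| maple | 0.050 M | 0.050 M | 3 equiv | 0.050 M | the very flask that is asked about, followed so far |  |
| flask | 0.050 M | 0.050 M | 3.00 equiv | 0.0500 M |  | 12 h |

maple run (percent of the left-handed substrate and right-handed substrate together charged)

| time / h | right-handed substrate / % | left-handed substrate / % | left-handed product / % |
|---|---|---|---|
| 0.500 | 48.1 | 0.1 | 48.5 |
| 0.833 | 46.8 | 0 | 48.9 |
| 1.50 | 45.7 | 0.5 | 47.4 |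
| 3.00 | 43.6 | 0 | 44.8 |
| 6.00 | 37.7 | 0 | 40.9 |

(scatter of a reading: 0.5 percentage points)

- whether the excess of right-handed substrate over left-handed substrate among what is left of the two reaches 95% by 12 h (yes / no)
- the highest excess of right-handed substrate over left-handed substrate among what is left of the two up to 12 h

- partner is single-handed; left-handed substrate and right-handed substrate are mirror images of each other, charged as a racemate, each of them at the stated concentration
- what was read earlier has a scatter of 0.5 percentage points, one standard deviation
- the handed part of partner does not stay in what it makes, so the products of the two hands are mirror images too

The bench rule turns the excess into a ceiling. The permitted ratio, one minus the excess over one plus the excess, is the most left-handed substrate that may stand per unit of right-handed substrate, and at 95% it is 2.56%. In the maple run at 0.500 h, the 48.1% of right-handed substrate permits 1.23% of left-handed substrate, and the reading of 0.1% lies below that, so the rule says yes at the first reading.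

The rule stops working where the ceiling sinks into the scatter: a ceiling of 0.5 percentage points belongs to 19.5% of right-handed substrate, and below that a zero reading of left-handed substrate no longer stands one scatter clear of the ceiling. In the maple run the right-handed substrate falls by 0.0189 /h as a fraction of the charge, so a straight line gives 26.4% at 12 h, which is more than the border. The reckoning here commits to yes. With left-handed substrate one scatter above its zero reading at 6.00 h, the excess there comes to 97.4%, so this reckoning, an estimate, puts the top between that and full excess.

The forecast says yes, with a top of 99.9%, on this ground: “Neither trend shows left-handed substrate coming back.”

The flask answers yes, with a top of 100%.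

    partner ⇌ dormant form (K = 0.110, k = 0.00553 /min)
    partner + right-handed substrate → right-handed product (k = 0.0189 /M/min)
    left-handed product ⇌ right-handed product (k = 7.39 × 10⁻⁴ /min)
    partner + protic impurity → quenched reagent (k = 1.69 /M/min)
    partner + left-handed substrate → left-handed product (k = 3.25 /M/min)

The flask passes 95% at 0.250 h, with 48.9% of right-handed substrate left, where the permitted ratio allows 1.25% of left-handed substrate. The turning of left-handed product into right-handed product runs with a backward turnover of 46% of the forward one, yet it leaves the excess of right-handed substrate over left-handed substrate at 12.0 h unchanged. At 12.0 h the flask holds 30.8% of right-handed substrate, more than the border; that amount permits 0.788% of left-handed substrate, and left-handed substrate stands at 0%.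

The readings are calculated with constants of no real substance.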